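**Strategy.** Everything rests on disconnecting the C4–C4a bond of the coumarin. C4 is a formyl-level carbon, and C4a lies ortho to the lactone oxygen on C8a and para to the C7 oxygen of ring A, the benzo ring (the C6 oxygen is para to C8a, not to C4a). An oxocarbenium ion tethered through an aryl ester can therefore close the pyranone ring by Friedel–Crafts attack and aromatize by loss of methanol in the same operation. The precursor is the 3,4-dimethoxyphenyl ester of a 2-aryloxy-3,3-dimethoxypropanoic acid; its aryloxy group (ring B) carries a bromine para to the ether oxygen, which later serves a Heck union with an acrylate of protected (R)-danshensu.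

Key step: step 5

Remark: the aryloxy-bearing carbon of compounds 5–10 is racemic and becomes sp2 in step 5; the single stereocenter of the target is carried unchanged from sodium (R)-danshensu, which is assumed to be commercially available.

**Route**

Step 1
Reactants: 1 4-bromo-2-methoxyphenol; 2 methyl bromoacetate
Product: 3 methyl 2-(4-bromo-2-methoxyphenoxy)acetate
Conditions: K2CO3, acetone, reflux
Reagents that add atoms: none
Why: Williamson ether synthesis in which the phenoxide displaces bromide from the activated primary α-bromo ester (SN2), while the aryl bromide and the methyl ester are inert to carbonate in acetone.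

Step 2
Reactants: 3 methyl 2-(4-bromo-2-methoxyphenoxy)acetate; 4 methyl formate
Product: 6 methyl 2-(4-bromo-2-methoxyphenoxy)-3,3-dimethoxypropanoate (racemic), via formyl ester 5 (not isolated)
Conditions: NaH, HCO2Me (excess), THF, 0 °C → rt; then HCl/MeOH (excess), HC(OMe)3, rt
Reagents that add atoms: trimethyl orthoformate COC(OC)OC; methanol CO
Why: Crossed Claisen condensation of the ester enolate with non-enolizable methyl formate is driven by the stabilized sodium enolate of 5, and acidification in methanol with orthoformate as water scavenger then turns the formyl carbon into its dimethyl acetal (acid-catalysed acetalization) before 5 can deformylate or self-condense.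

Step 3
Reactants: 6 methyl 2-(4-bromo-2-methoxyphenoxy)-3,3-dimethoxypropanoate
Product: 7 2-(4-bromo-2-methoxyphenoxy)-3,3-dimethoxypropanoic acid (racemic)
Conditions: LiOH, THF/H2O, 0 °C → rt; then cold 1 M HCl to pH 3
Reagents that add atoms: lithium hydroxide [Li+].[OH-]
Why: Ester saponification by acyl–oxygen cleavage, with the acetal inert to base and surviving the brief cold acidification because the flanking carboxyl and aryloxy groups disfavour its ionization.

Step 4
Reactants: 7 2-(4-bromo-2-methoxyphenoxy)-3,3-dimethoxypropanoic acid; 8 3,4-dimethoxyphenol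
Product: 9 3,4-dimethoxyphenyl 2-(4-bromo-2-methoxyphenoxy)-3,3-dimethoxypropanoate (racemic)
Conditions: DCC, DMAP (cat.), CH2Cl2, 0 °C → rt
Reagents that add atoms: none
Why: Steglich esterification, in which the O-acylisourea is passed to the phenol through the acylpyridinium ion under neutral conditions that leave the acetal untouched, so the acyl group is placed on the future lactone oxygen before any C–C bond is made.

Step 5
Reactants: 9 3,4-dimethoxyphenyl 2-(4-bromo-2-methoxyphenoxy)-3,3-dimethoxypropanoate
Product: 11 3-(4-bromo-2-methoxyphenoxy)-6,7-dimethoxy-2H-chromen-2-one, via 4-methoxychromanone 10 (not isolated)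
Conditions: MeSO3H, CH2Cl2, 0 °C → rt
Reagents that add atoms: none
Why: Methanesulfonic acid ionizes the acetal of 9 to a methoxy-oxocarbenium ion at the future C4, which is attacked by the ester-ring carbon ortho to the acyloxy group and para to the 3-methoxy group (the future C4a, para to the C7 oxygen) in an intramolecular Friedel–Crafts alkylation; rearomatization gives 10, and acid-promoted loss of methanol across C3–C4 (benzylic ionization assisted by the C7 oxygen, then loss of the C3 proton) should deliver the aromatic 2-pyranone. The closest known reaction type is the stepwise Pechmann cyclization of aryl 3,3-dialkoxypropanoates and aryl 3-alkoxyacrylates to 4-unsubstituted coumarins in strong acid. The pyranone closes in a 6-exo-trig mode with respect to the C=O+ bond of the oxocarbenium ion, with the C4a–C8a bond of ring A endocyclic. No stereocenter is created, since the racemic carbon of 9 and both sp3 carbons of 10 become sp2 in 11. The step needs attack on ring A and not on the carbon of ring B ortho to the ether oxygen (a five-membered closure leading to a benzofuran-2-carboxylate), and attack at the carbon para to methoxy and not at the carbon flanked by the two oxygens of the ester ring. Para-methoxy activation, the less strained six-membered transition state, inductive deactivation of ring B by bromine, steric shielding of the flanked carbon and the preformed ester tether should secure this.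

Step 6
Reactants: 11 3-(4-bromo-2-methoxyphenoxy)-6,7-dimethoxy-2H-chromen-2-one
Product: 12 3-(4-bromo-2-hydroxyphenoxy)-6,7-dihydroxy-2H-chromen-2-one
Conditions: BBr3, CH2Cl2, −78 °C → rt; then H2O
Reagents that add atoms: none
Why: Lewis-acid ether cleavage in which bromide attacks the methyl group of each boron-complexed aryl methyl ether (SN2), while the C3–O–aryl ether has no sp3 carbon to attack and the lactone and aryl bromide are stable to BBr3.

Step 7
Reactants: 12 3-(4-bromo-2-hydroxyphenoxy)-6,7-dihydroxy-2H-chromen-2-one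
Product: 13 3-[4-bromo-2-(methoxymethoxy)phenoxy]-6,7-bis(methoxymethoxy)-2H-chromen-2-one
Conditions: MOMCl, i-Pr2NEt, CH2Cl2/DMF, 0 °C → rt
Reagents that add atoms: chloromethyl methyl ether COCCl
Why: O-alkylation of the three phenols by the highly electrophilic α-chloro ether (MOM acetal protection), which removes the acidic and chelating catechol functions ahead of the palladium step and leaves the lactone intact under amine base.

Step 8
Reactants: 14 sodium (R)-3-(3,4-dihydroxyphenyl)-2-hydroxypropanoate (sodium (R)-danshensu)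
Product: 15 methoxymethyl (R)-3-[3,4-bis(methoxymethoxy)phenyl]-2-hydroxypropanoate
Conditions: MOMCl (3.1 equiv), K2CO3, DMF, 0 °C
Reagents that add atoms: chloromethyl methyl ether COCCl
Why: Chemoselective O-alkylation, in which the carboxylate and the two carbonate-generated phenoxides react far faster than the neutral, hindered α-hydroxyl next to the ester, so that at low temperature with stoichiometric reagent the secondary alcohol should stay free and the stereocenter is not touched.

Step 9
Reactants: 15 methoxymethyl (R)-3-[3,4-bis(methoxymethoxy)phenyl]-2-hydroxypropanoate; 16 acryloyl chloride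
Product: 17 methoxymethyl (R)-2-(acryloyloxy)-3-[3,4-bis(methoxymethoxy)phenyl]propanoate
Conditions: Et3N, CH2Cl2, −20 → 0 °C
Reagents that add atoms: none
Why: O-acylation of the secondary alcohol by the acid chloride with amine as HCl scavenger, which leaves the C–O bond of the stereocenter intact so that the R configuration is retained.

Step 10
Reactants: 13 3-[4-bromo-2-(methoxymethoxy)phenoxy]-6,7-bis(methoxymethoxy)-2H-chromen-2-one; 17 methoxymethyl (R)-2-(acryloyloxy)-3-[3,4-bis(methoxymethoxy)phenyl]propanoate
Product: 18 methoxymethyl (R)-2-{[(E)-3-{4-[(6,7-bis(methoxymethoxy)-2-oxo-2H-chromen-3-yl)oxy]-3-(methoxymethoxy)phenyl}prop-2-enoyl]oxy}-3-[3,4-bis(methoxymethoxy)phenyl]propanoate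
Conditions: Pd(OAc)2 (5 mol %), P(o-tol)3 (10 mol %), Et3N, DMF, 90 °C
Reagents that add atoms: none
Why: Mizoroki–Heck reaction, in which oxidative addition of the aryl bromide to zerovalent palladium, syn insertion at the acrylate β-carbon and syn β-hydride elimination should give the E-cinnamate, while the α-acyloxy ester stereocenter is not enolized by triethylamine and the MOM groups and lactone tolerate the anhydrous basic medium.

Step 11
Reactants: 18 methoxymethyl (R)-2-{[(E)-3-{4-[(6,7-bis(methoxymethoxy)-2-oxo-2H-chromen-3-yl)oxy]-3-(methoxymethoxy)phenyl}prop-2-enoyl]oxy}-3-[3,4-bis(methoxymethoxy)phenyl]propanoate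
Product: 19 (R)-3-(3,4-dihydroxyphenyl)-2-{[(E)-3-{4-[(6,7-dihydroxy-2-oxo-2H-chromen-3-yl)oxy]-3-hydroxyphenyl}prop-2-enoyl]oxy}propanoic acid (target)
Conditions: 3 M HCl (aq)/THF, 40 °C
Reagents that add atoms: none
Why: Acid-catalysed acetal hydrolysis of the five MOM aryl ethers and the MOM ester, with water trapping the methoxymethyl cation as formaldehyde and methanol, while the cinnamate ester, lactone, aryl vinyl ether and E-alkene are stable to dilute aqueous acid and the stereocenter cannot epimerize without base.

**Compound list**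

1 | 4-bromo-2-methoxyphenol | COc1cc(Br)ccc1O | starting material
2 | methyl bromoacetate | BrCC(=O)OC | starting material
3 | methyl 2-(4-bromo-2-methoxyphenoxy)acetate | COC(=O)COc1ccc(Br)cc1OC | intermediate
4 | methyl formate | COC=O | starting material
5 | methyl 2-(4-bromo-2-methoxyphenoxy)-3-oxopropanoate (racemic; formed as its sodium enolate, not isolated) | COC(=O)C(C=O)Oc1ccc(Br)cc1OC | intermediate
6 | methyl 2-(4-bromo-2-methoxyphenoxy)-3,3-dimethoxypropanoate (racemic) | COC(OC)C(Oc1ccc(Br)cc1OC)C(=O)OC | intermediate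
7 | 2-(4-bromo-2-methoxyphenoxy)-3,3-dimethoxypropanoic acid (racemic) | COC(OC)C(Oc1ccc(Br)cc1OC)C(=O)O | intermediate
8 | 3,4-dimethoxyphenol | COc1ccc(O)cc1OC | starting material
9 | 3,4-dimethoxyphenyl 2-(4-bromo-2-methoxyphenoxy)-3,3-dimethoxypropanoate (racemic) | COC(OC)C(Oc1ccc(Br)cc1OC)C(=O)Oc1ccc(OC)c(OC)c1 | intermediate
10 | 3-(4-bromo-2-methoxyphenoxy)-4,6,7-trimethoxychroman-2-one (racemic diastereomer mixture, not isolated) | COC1C(Oc2ccc(Br)cc2OC)C(=O)Oc2cc(OC)c(OC)cc12 | intermediate
11 | 3-(4-bromo-2-methoxyphenoxy)-6,7-dimethoxy-2H-chromen-2-one | COc1cc(Br)ccc1Oc1cc2cc(OC)c(OC)cc2oc1=O | intermediate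
12 | 3-(4-bromo-2-hydroxyphenoxy)-6,7-dihydroxy-2H-chromen-2-one | Oc1cc(Br)ccc1Oc1cc2cc(O)c(O)cc2oc1=O | intermediate
13 | 3-[4-bromo-2-(methoxymethoxy)phenoxy]-6,7-bis(methoxymethoxy)-2H-chromen-2-one | COCOc1cc(Br)ccc1Oc1cc2cc(OCOC)c(OCOC)cc2oc1=O | intermediate
14 | sodium (R)-3-(3,4-dihydroxyphenyl)-2-hydroxypropanoate (sodium (R)-danshensu) | O[C@H](Cc1ccc(O)c(O)c1)C(=O)[O-].[Na+] | starting material
15 | methoxymethyl (R)-3-[3,4-bis(methoxymethoxy)phenyl]-2-hydroxypropanoate | O[C@H](Cc1ccc(OCOC)c(OCOC)c1)C(=O)OCOC | intermediate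
16 | acryloyl chloride | C=CC(=O)Cl | starting material
17 | methoxymethyl (R)-2-(acryloyloxy)-3-[3,4-bis(methoxymethoxy)phenyl]propanoate | C=CC(=O)O[C@H](Cc1ccc(OCOC)c(OCOC)c1)C(=O)OCOC | intermediate
18 | methoxymethyl (R)-2-{[(E)-3-{4-[(6,7-bis(methoxymethoxy)-2-oxo-2H-chromen-3-yl)oxy]-3-(methoxymethoxy)phenyl}prop-2-enoyl]oxy}-3-[3,4-bis(methoxymethoxy)phenyl]propanoate | O=C(/C=C/c1ccc(Oc2cc3cc(OCOC)c(OCOC)cc3oc2=O)c(OCOC)c1)O[C@H](Cc1ccc(OCOC)c(OCOC)c1)C(=O)OCOC | intermediate
19 | (R)-3-(3,4-dihydroxyphenyl)-2-{[(E)-3-{4-[(6,7-dihydroxy-2-oxo-2H-chromen-3-yl)oxy]-3-hydroxyphenyl}prop-2-enoyl]oxy}propanoic acid | O=C(/C=C/c1ccc(Oc2cc3cc(O)c(O)cc3oc2=O)c(O)c1)O[C@H](Cc1ccc(O)c(O)c1)C(=O)O | target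

**Step count**

Total step count: 11 (steps 8 and 9 build the acrylate fragment). Longest linear sequence: 9 steps (steps 1–7, 10 and 11, from 4-bromo-2-methoxyphenol).

**Steps most likely to fail**

Step 5. The oxocarbenium ion may close onto ring B in a five-membered mode (benzofuran pathway), or the aryl ester may be cleaved or suffer acyl migration in the strong acid before the C–C bond forms. The fallback sets out from 3 and comes back at 11, closing the pyranone by carbonyl condensation at C3–C4 with the C4–C4a bond already in place. Ester 3 would be saponified (LiOH, THF/H2O) to 2-(4-bromo-2-methoxyphenoxy)acetic acid F1. This acid would be esterified (DCC, DMAP, CH2Cl2) with commercial 2-hydroxy-4,5-dimethoxybenzaldehyde (COc1cc(O)c(C=O)cc1OC) to give 2-formyl-4,5-dimethoxyphenyl 2-(4-bromo-2-methoxyphenoxy)acetate F2. DBU in MeCN (or Ac2O/Et3N with heating, Perkin conditions) should then effect intramolecular Knoevenagel-type aldol condensation of the activated methylene onto the ortho aldehyde and dehydration to 11, with the regiochemistry fixed by the aldehyde.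

Step 10. Oxidative addition into the electron-rich aryl bromide may be slow, so that thermal polymerization of the acrylate, loss of the MOM ester or base-induced erosion at the α-stereocenter compete. The fallback sets out from 13 (with 15) and comes back at 18, keeping the chiral fragment out of the palladium step. Bromide 13 would be coupled with acrylic acid (Pd(OAc)2, P(o-tol)3, Et3N, DMF, 100 °C, where forcing conditions and excess alkene are harmless) to give (E)-3-{4-[(6,7-bis(methoxymethoxy)-2-oxo-2H-chromen-3-yl)oxy]-3-(methoxymethoxy)phenyl}prop-2-enoic acid F3. This acid would then be joined to alcohol 15 by Steglich esterification (DCC, DMAP, CH2Cl2, 0 °C → rt) to give 18.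

Step 11. Unmasking of six acetal groups may be incomplete, or the acid strength then required may hydrolyse the α-acyloxy ester link and let the released formaldehyde equivalent hydroxymethylate the free catechol rings. The fallback sets out from 12 and 14 and comes back at 19, replacing all five phenolic MOM ethers by silyl ethers that are removed with fluoride.
- Triol 12 would be silylated (TBSCl, imidazole, DMF) to 3-[4-bromo-2-(tert-butyldimethylsilyloxy)phenoxy]-6,7-bis(tert-butyldimethylsilyloxy)-2H-chromen-2-one F4.
- Salt 14 would be alkylated at the carboxylate only (MOMCl, 1 equiv, DMF, 0 °C, no added base) to methoxymethyl (R)-3-(3,4-dihydroxyphenyl)-2-hydroxypropanoate F5.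
- The two phenols of F5 would be silylated in preference to the hindered α-hydroxyl (TBSCl, 2.1 equiv, imidazole, CH2Cl2, 0 °C) to give methoxymethyl (R)-3-[3,4-bis(tert-butyldimethylsilyloxy)phenyl]-2-hydroxypropanoate F6.
- Acryloyl chloride and Et3N would convert F6 into methoxymethyl (R)-2-(acryloyloxy)-3-[3,4-bis(tert-butyldimethylsilyloxy)phenyl]propanoate F7.
- Heck coupling of F4 with F7 (Pd(OAc)2, P(o-tol)3, Et3N, MeCN, 80 °C) would give methoxymethyl (R)-2-{[(E)-3-{4-[(6,7-bis(tert-butyldimethylsilyloxy)-2-oxo-2H-chromen-3-yl)oxy]-3-(tert-butyldimethylsilyloxy)phenyl}prop-2-enoyl]oxy}-3-[3,4-bis(tert-butyldimethylsilyloxy)phenyl]propanoate F8.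
- Et3N·3HF in THF would remove the five aryl silyl ethers, and brief 1 M HCl (aq)/THF at rt would hydrolyse the single, very labile MOM ester to give 19.

**Further compounds**

F1 | step 5 | 2-(4-bromo-2-methoxyphenoxy)acetic acid | OC(=O)COc1ccc(Br)cc1OC
F2 | step 5 | 2-formyl-4,5-dimethoxyphenyl 2-(4-bromo-2-methoxyphenoxy)acetate | COc1cc(C=O)c(OC(=O)COc2ccc(Br)cc2OC)cc1OC
F3 | step 10 | (E)-3-{4-[(6,7-bis(methoxymethoxy)-2-oxo-2H-chromen-3-yl)oxy]-3-(methoxymethoxy)phenyl}prop-2-enoic acid | OC(=O)/C=C/c1ccc(Oc2cc3cc(OCOC)c(OCOC)cc3oc2=O)c(OCOC)c1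
F4 | step 11 | 3-[4-bromo-2-(tert-butyldimethylsilyloxy)phenoxy]-6,7-bis(tert-butyldimethylsilyloxy)-2H-chromen-2-one | CC(C)(C)[Si](C)(C)Oc1cc(Br)ccc1Oc1cc2cc(O[Si](C)(C)C(C)(C)C)c(O[Si](C)(C)C(C)(C)C)cc2oc1=O
F5 | step 11 | methoxymethyl (R)-3-(3,4-dihydroxyphenyl)-2-hydroxypropanoate | O[C@H](Cc1ccc(O)c(O)c1)C(=O)OCOC
F6 | step 11 | methoxymethyl (R)-3-[3,4-bis(tert-butyldimethylsilyloxy)phenyl]-2-hydroxypropanoate | O[C@H](Cc1ccc(O[Si](C)(C)C(C)(C)C)c(O[Si](C)(C)C(C)(C)C)c1)C(=O)OCOC
F7 | step 11 | methoxymethyl (R)-2-(acryloyloxy)-3-[3,4-bis(tert-butyldimethylsilyloxy)phenyl]propanoate | C=CC(=O)O[C@H](Cc1ccc(O[Si](C)(C)C(C)(C)C)c(O[Si](C)(C)C(C)(C)C)c1)C(=O)OCOC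
F8 | step 11 | methoxymethyl (R)-2-{[(E)-3-{4-[(6,7-bis(tert-butyldimethylsilyloxy)-2-oxo-2H-chromen-3-yl)oxy]-3-(tert-butyldimethylsilyloxy)phenyl}prop-2-enoyl]oxy}-3-[3,4-bis(tert-butyldimethylsilyloxy)phenyl]propanoate | O=C(/C=C/c1ccc(Oc2cc3cc(O[Si](C)(C)C(C)(C)C)c(O[Si](C)(C)C(C)(C)C)cc3oc2=O)c(O[Si](C)(C)C(C)(C)C)c1)O[C@H](Cc1ccc(O[Si](C)(C)C(C)(C)C)c(O[Si](C)(C)C(C)(C)C)c1)C(=O)OCOC
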